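**Plan**

1. The last cut (step 11) breaks the bond from the ketal carbon to the ring-fusion CH and takes one oxygen out of the naphthodioxine. This leads back to spiroketal 21, whose ketal carbon lies in a five-membered 2H-naphtho[1,8-bc]furan ring (O, ketal C, naphthalene C8, C8a, C1) and also holds the tertiary carbinol oxygen.
2. Enabling feature: the ketal carbon carries a ring-oxygen lone pair and an aryl carbon (C8) that can shift from carbon to a peroxide oxygen (Criegee). It also stands 1,4 to the only enolisable CH2 of the cyclopentenone, so the dioxinylium ion formed by the ring expansion can close the indane ring 5-exo.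
3. Earlier cuts: enone C=C (IBX), carbinol C–O (asymmetric conjugate borylation/oxidation), aryl–cyclopentenyl bond (Suzuki), naphthyl–carbinol bond (aryllithium + aldehyde), formyl carbon (carbonylation), and the two aryl–acyl bonds of the third phenalene ring (malonyl dichloride + 1,8-dimethoxynaphthalene).
4. Forward ring order: phenalene-1,3-dione ring (step 1), naphthofuran ring (step 6), 9-hydroxyphenalenone unmasked by reductive carbonyl transposition (step 7), cyclopentenone attached (step 8), spiroketal rings (step 9), enone (step 10), then dioxine and indane rings (step 11).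
5. Stereochemistry: the carbinol carbon is set by the CuCl/QuinoxP*-catalysed borylation of step 9 and locked in the spiroketal. The CH centre follows in step 11 from the forced cis-fusion of the two five-membered rings.

Key step: step 11

Remark: the 9-hydroxyphenalenone is written as one of its two rapidly exchanging tautomers. Compounds 9–15 and 17–22 are used as mixtures at the naphthofuran (or carbinol) carbon, which becomes planar in step 11 and is not a stereocentre in 26.

**Step 1**
Reactants: 1 1,8-dimethoxynaphthalene; 2 malonyl dichloride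
Product: 3 3-hydroxy-6,7-dimethoxy-1H-phenalen-1-one
Conditions: AlCl3 (2.5 equiv), PhNO2, 0 °C to rt; 1 M HCl
Reagents that add atoms: none
Why: Double Friedel–Crafts acylation at C4 and C5 (each para to a methoxy group and peri to each other) should close the six-membered ring and give the enolised phenalene-1,3-dione, as in the malonyl dichloride route to 3-hydroxyphenalenones.

**Step 2**
Reactants: 3 3-hydroxy-6,7-dimethoxy-1H-phenalen-1-one
Product: 4 2-chloro-3-hydroxy-6,7-dimethoxy-1H-phenalen-1-one
Conditions: NCS (1.0 equiv), CH2Cl2, 0 °C to rt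
Reagents that add atoms: N-chlorosuccinimide, O=C1CCC(=O)N1Cl
Why: Electrophilic α-chlorination of the enolised cyclic 1,3-diketone at its only nucleophilic carbon should install a placeholder for the later cross-coupling.

**Step 3**
Reactants: 4 2-chloro-3-hydroxy-6,7-dimethoxy-1H-phenalen-1-one
Product: 5 2-chloro-6,7-dimethoxy-1-oxo-1H-phenalen-3-yl trifluoromethanesulfonate
Conditions: Tf2O, Et3N, CH2Cl2, −78 °C
Reagents that add atoms: trifluoromethanesulfonic anhydride, O=S(=O)(OS(=O)(=O)C(F)(F)F)C(F)(F)F
Why: O-Triflation of the mirror-symmetric vinylogous acid can give only one enol triflate and turns C3 into a cross-coupling site.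

**Step 4**
Reactants: 5 2-chloro-6,7-dimethoxy-1-oxo-1H-phenalen-3-yl trifluoromethanesulfonate
Product: 6 2-chloro-6,7-dimethoxy-1-oxo-1H-phenalene-3-carbaldehyde
Conditions: Pd(OAc)2 (5 mol%), 1,3-bis(diphenylphosphino)propane (5 mol%), CO (1 atm), Et3SiH, Et3N, DMF, 60 °C
Reagents that add atoms: carbon monoxide, [C-]#[O+]
Why: Palladium-catalysed reductive carbonylation (formylation) of a vinylogous acyl triflate, with oxidative addition at C–OTf expected to be much faster than at the vinyl C–Cl bond.

**Step 5**
Reactants: 6 2-chloro-6,7-dimethoxy-1-oxo-1H-phenalene-3-carbaldehyde; 7 8-bromonaphthalen-1-ol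
Product: 9 2-chloro-3-[hydroxy(8-hydroxynaphthalen-1-yl)methyl]-6,7-dimethoxy-1H-phenalen-1-one, via dilithio naphtholate 8 (not isolated)
Conditions: 7, n-BuLi (1.0 equiv) then t-BuLi (2.0 equiv), THF, −78 °C; add 6, −78 °C; aq. NH4Cl
Reagents that add atoms: none
Why: Bromine–lithium exchange on the lithium naphtholate gives a peri-lithio aryl nucleophile that should add 1,2 to the aldehyde, the most electrophilic carbonyl (the ring ketone is a vinylogous ester deactivated by both methoxy groups); the new carbinol centre forms as a racemate and is planarised later.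

**Step 6**
Reactants: 9 2-chloro-3-[hydroxy(8-hydroxynaphthalen-1-yl)methyl]-6,7-dimethoxy-1H-phenalen-1-one
Product: 11 2-chloro-6,7-dimethoxy-3-(2-methoxy-2H-naphtho[1,8-bc]furan-2-yl)-1H-phenalen-1-one, via hydroxy ketone 10 (not isolated)
Conditions: MnO2 (activated, excess), CH2Cl2, rt; filter; MeOH, PPTS (cat.), 3 Å molecular sieves, 40 °C
Reagents that add atoms: methanol, CO
Why: MnO2 oxidation of the allylic/benzylic carbinol gives the ketone, which should close with the peri-hydroxyl to the five-membered lactol and be fixed as its methyl ketal (acid-catalysed ketalisation via the cyclic oxocarbenium ion); this builds the naphthofuran ring and shields the ketone from the hydride of step 7.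

**Step 7**
Reactants: 11 2-chloro-6,7-dimethoxy-3-(2-methoxy-2H-naphtho[1,8-bc]furan-2-yl)-1H-phenalen-1-one
Product: 15 5-chloro-9-hydroxy-6-(2-methoxy-2H-naphtho[1,8-bc]furan-2-yl)-1H-phenalen-1-one, via phenalenol 12 (not isolated), via methoxy ketone 13 (not isolated), via isomeric methoxy ketone 14 (not isolated)
Conditions: i-Bu2AlH (1.5 equiv), CH2Cl2, −78 °C; then AcOH/NaOAc buffer (pH 5), THF/H2O, rt; then 1 M NaOH, MeOH, 40 °C; AcOH to pH 5
Reagents that add atoms: water, O; sodium hydroxide, [Na+].[OH-]
Why: Stork–Danheiser-type reductive carbonyl transposition: 1,2-reduction gives a phenalenol that ionises to the dimethoxy-stabilised phenalenium ion, water adds at either methoxy-bearing carbon (13 or 14) and hydroxide saponifies the remaining vinylogous methyl ester, so the former ketone carbon ends as aromatic CH and the methoxy carbons become the C=O/OH pair of the 9-hydroxyphenalenone.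

**Step 8**
Reactants: 15 5-chloro-9-hydroxy-6-(2-methoxy-2H-naphtho[1,8-bc]furan-2-yl)-1H-phenalen-1-one; 16 3-(4,4,5,5-tetramethyl-1,3,2-dioxaborolan-2-yl)cyclopent-2-en-1-one
Product: 17 9-hydroxy-6-(2-methoxy-2H-naphtho[1,8-bc]furan-2-yl)-5-(3-oxocyclopent-1-en-1-yl)-1H-phenalen-1-one
Conditions: Pd(OAc)2 (5 mol%), SPhos (10 mol%), K3PO4 (4 equiv), 1,4-dioxane/H2O, 70 °C
Reagents that add atoms: none
Why: Suzuki–Miyaura coupling of the hindered aryl chloride (dialkylbiarylphosphine ligand) with the vinylogous acyl boronate should attach the 3-oxocyclopentenyl group.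

**Step 9**
Reactants: 17 9-hydroxy-6-(2-methoxy-2H-naphtho[1,8-bc]furan-2-yl)-5-(3-oxocyclopent-1-en-1-yl)-1H-phenalen-1-one
Product: 20 saturated spiroketal (cyclic ketal between the naphthofuran carbon and the new tertiary hydroxyl), via tertiary boronate 18 (not isolated), via tertiary alcohol 19 (not isolated)
Conditions: CuCl (10 mol%), 2,3-bis(tert-butylmethylphosphino)quinoxaline (QuinoxP*, 12 mol%, the enantiomer that gives (S)-18), NaOt-Bu (1.3 equiv), B2pin2 (1.5 equiv), MeOH (3 equiv), THF, rt; then NaBO3·4H2O, THF/H2O, rt; then PPTS, CH2Cl2, 4 Å molecular sieves, rt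
Reagents that add atoms: sodium perborate, [Na+].[Na+].O[B-]1(O)OO[B-](O)(O)OO1
Why: Copper-catalysed enantioselective conjugate borylation of a β-aryl cyclic enone places boron on the β-carbon with ligand-controlled facial selectivity, and stereoretentive C–B oxidation gives the tertiary carbinol; acid then exchanges the ketal methoxy group for this hydroxyl, locking the aldol as a spiroketal that cannot undergo retro-aldol cleavage.

**Step 10**
Reactants: 20 saturated spiroketal
Product: 21 enone spiroketal
Conditions: IBX (2.5 equiv), 4-methoxypyridine N-oxide (2.5 equiv), DMSO, 25 °C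
Reagents that add atoms: none
Why: IBX dehydrogenation of the ketone to the enone; only the CH2–CH2 side can be desaturated because the other β-carbon is the quaternary spiro carbon.

**Step 11**
Reactants: 21 enone spiroketal
Product: 26 spiropreussione B, via silylperoxy ketal 22 (not isolated), via orthoester 23 (not isolated), via dioxinylium triflate 24 (not isolated), via bis-silyl ether 25 (not isolated)
Conditions: Me3SiOOSiMe3 (1.1 equiv), TMSOTf (0.2 equiv), CH2Cl2, −78 to −30 °C; then Et3N (2.5 equiv), TMSOTf (3.0 equiv), −78 to 0 °C; then 1 M HCl, THF, 0 °C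
Reagents that add atoms: bis(trimethylsilyl) peroxide, C[Si](C)(C)OO[Si](C)(C)C
Why: Proposed new method: TMSOTf opens the spiroketal at its tertiary alkoxy oxygen to the 2-aryl-naphtho[1,8-bc]furan-2-ylium ion, which adds Me3SiOOSiMe3 to give peroxy ketal 22; a Criegee (Baeyer–Villiger-type) 1,2-shift of naphthalene C8 from the ketal carbon to the proximal peroxide oxygen, assisted by the ring-oxygen lone pair and with loss of Me3SiO–, inserts oxygen into the five-membered O–C–C8 ring and gives the six-membered naphtho[1,8-de][1,3]dioxin-2-ylium ion, which the neighbouring silyl ether stores as orthoester 23. Et3N/TMSOTf then convert the cyclopentenone into its 2-silyloxy diene and re-ionise the orthoester at the alkyl oxygen to ion 24, whose enol carbon adds to the cationic carbon (Mukaiyama-type addition to an orthoester) and closes the indane ring. The closest known reactions are the Baeyer–Villiger oxidation with Me3SiOOSiMe3/TMSOTf, the Criegee rearrangement of α-alkoxy hydroperoxides to dialkoxycarbenium ions, and the TMSOTf-mediated addition of enol silanes to orthoesters and acetals; their merger with a carbon nucleophile in place of water is untested. Ring closures: the dioxine by ring expansion (five to six members, aryl shift from C to O), the carbocycle by 5-exo-trig (enolexo) attack. The new CH stereocentre is dictated by the existing carbinol carbon, because two fused five-membered rings can only be cis-fused. The step needs C8 of the naphthol to migrate rather than the phenalenone carbon (the latter is electron-poor and carbonyl-conjugated, and ring expansion releases strain), and needs C–C bond formation at the CH2 between carbinol and ketone (the only enolisable position, since the other α-carbon is vinylic).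

**Compound list**

1 | 1,8-dimethoxynaphthalene | COc1cccc2cccc(OC)c12 | starting material
2 | malonyl dichloride | O=C(Cl)CC(=O)Cl | starting material
3 | 3-hydroxy-6,7-dimethoxy-1H-phenalen-1-one | O=C1C=C(O)c2ccc(OC)c3c(OC)ccc1c23 | intermediate
4 | 2-chloro-3-hydroxy-6,7-dimethoxy-1H-phenalen-1-one | O=C1C(Cl)=C(O)c2ccc(OC)c3c(OC)ccc1c23 | intermediate
5 | 2-chloro-6,7-dimethoxy-1-oxo-1H-phenalen-3-yl trifluoromethanesulfonate | O=C1C(Cl)=C(OS(=O)(=O)C(F)(F)F)c2ccc(OC)c3c(OC)ccc1c23 | intermediate
6 | 2-chloro-6,7-dimethoxy-1-oxo-1H-phenalene-3-carbaldehyde | O=C1C(Cl)=C(C=O)c2ccc(OC)c3c(OC)ccc1c23 | intermediate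
7 | 8-bromonaphthalen-1-ol | Oc1cccc2cccc(Br)c12 | starting material
8 | lithium 8-lithionaphthalen-1-olate | [Li]Oc1cccc2cccc([Li])c12 | intermediate
9 | 2-chloro-3-[hydroxy(8-hydroxynaphthalen-1-yl)methyl]-6,7-dimethoxy-1H-phenalen-1-one (racemic) | O=C1C(Cl)=C(C(O)c4cccc5cccc(O)c45)c2ccc(OC)c3c(OC)ccc1c23 | intermediate
10 | 2-chloro-3-(8-hydroxy-1-naphthoyl)-6,7-dimethoxy-1H-phenalen-1-one | O=C1C(Cl)=C(C(=O)c4cccc5cccc(O)c45)c2ccc(OC)c3c(OC)ccc1c23 | intermediate
11 | 2-chloro-6,7-dimethoxy-3-(2-methoxy-2H-naphtho[1,8-bc]furan-2-yl)-1H-phenalen-1-one (racemic) | O=C1C(Cl)=C(C4(OC)Oc5cccc6cccc4c56)c2ccc(OC)c3c(OC)ccc1c23 | intermediate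
12 | 2-chloro-6,7-dimethoxy-3-(2-methoxy-2H-naphtho[1,8-bc]furan-2-yl)-1H-phenalen-1-ol (stereoisomer mixture) | OC1C(Cl)=C(C4(OC)Oc5cccc6cccc4c56)c2ccc(OC)c3c(OC)ccc1c23 | intermediate
13 | 5-chloro-9-methoxy-6-(2-methoxy-2H-naphtho[1,8-bc]furan-2-yl)-1H-phenalen-1-one | O=C1C=Cc2cc(Cl)c(C4(OC)Oc5cccc6cccc4c56)c3ccc(OC)c1c23 | intermediate
14 | 5-chloro-9-methoxy-4-(2-methoxy-2H-naphtho[1,8-bc]furan-2-yl)-1H-phenalen-1-one | COc1ccc2cc(Cl)c(C4(OC)Oc5cccc6cccc4c56)c3C=CC(=O)c1c23 | intermediate
15 | 5-chloro-9-hydroxy-6-(2-methoxy-2H-naphtho[1,8-bc]furan-2-yl)-1H-phenalen-1-one (racemic) | O=C1C=Cc2cc(Cl)c(C4(OC)Oc5cccc6cccc4c56)c3ccc(O)c1c23 | intermediate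
16 | 3-(4,4,5,5-tetramethyl-1,3,2-dioxaborolan-2-yl)cyclopent-2-en-1-one | O=C1C=C(B2OC(C)(C)C(C)(C)O2)CC1 | starting material
17 | 9-hydroxy-6-(2-methoxy-2H-naphtho[1,8-bc]furan-2-yl)-5-(3-oxocyclopent-1-en-1-yl)-1H-phenalen-1-one (racemic) | O=C1C=Cc2cc(C7=CC(=O)CC7)c(C4(OC)Oc5cccc6cccc4c56)c3ccc(O)c1c23 | intermediate
18 | 9-hydroxy-6-(2-methoxy-2H-naphtho[1,8-bc]furan-2-yl)-5-[(1S)-3-oxo-1-(pinacolatoboryl)cyclopentyl]-1H-phenalen-1-one (either ketal epimer) | O=C1C=Cc2cc([C@@]7(B8OC(C)(C)C(C)(C)O8)CCC(=O)C7)c(C4(OC)Oc5cccc6cccc4c56)c3ccc(O)c1c23 | intermediate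
19 | 9-hydroxy-5-[(1R)-1-hydroxy-3-oxocyclopentyl]-6-(2-methoxy-2H-naphtho[1,8-bc]furan-2-yl)-1H-phenalen-1-one (either ketal epimer) | O=C1C=Cc2cc([C@@]7(O)CCC(=O)C7)c(C4(OC)Oc5cccc6cccc4c56)c3ccc(O)c1c23 | intermediate
20 | saturated spiroketal: a 2,5-dihydrofuran fused across C5–C6 of the 9-hydroxyphenalenone, one ring carbon being the spiro carbon of a 3-oxocyclopentane (R, from the carbinol) and the other the spiro carbon of the 2H-naphtho[1,8-bc]furan (either configuration) | O=C1C=Cc2cc3c(c4ccc(O)c1c24)C5(Oc6cccc7cccc5c67)O[C@@]38CCC(=O)C8 | intermediate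
21 | enone spiroketal: as 20 with the 4-oxocyclopent-2-ene ring (same spatial arrangement at the carbinol-derived carbon; either configuration at the naphthofuran carbon) | O=C1C=Cc2cc3c(c4ccc(O)c1c24)C5(Oc6cccc7cccc5c67)O[C@@]38C=CC(=O)C8 | intermediate
22 | silylperoxy ketal: 2-aryl-2-(trimethylsilylperoxy)-2H-naphtho[1,8-bc]furan with the tertiary alcohol as its trimethylsilyl ether | O=C1C=Cc2cc([C@@]7(O[Si](C)(C)C)C=CC(=O)C7)c(C4(OO[Si](C)(C)C)Oc5cccc6cccc4c56)c3ccc(O)c1c23 | intermediate
23 | orthoester: the naphtho[1,8-de][1,3]dioxine C2 also bound to the tertiary alkoxy oxygen | O=C1C=Cc2cc3c(c4ccc(O)c1c24)C5(Oc6cccc7cccc(c67)O5)O[C@@]38C=CC(=O)C8 | intermediate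
24 | 2-aryl-naphtho[1,8-de][1,3]dioxin-2-ylium triflate with the silyloxy diene, silyl ether and O-silylated phenalenone | O=C1C=Cc2cc([C@@]7(O[Si](C)(C)C)C=CC(O[Si](C)(C)C)=C7)c([C+]4Oc5cccc6cccc(c56)O4)c3ccc(O[Si](C)(C)C)c1c23.[O-]S(=O)(=O)C(F)(F)F | intermediate
25 | bis(trimethylsilyl) ether of 26 (tertiary and phenalenone oxygens) | O=C1C=Cc2cc3c(c4ccc(O[Si](C)(C)C)c1c24)C1(Oc2cccc4cccc(c24)O1)[C@@H]1C(=O)C=C[C@]31O[Si](C)(C)C | intermediate
26 | spiropreussione B (carbinol carbon R, ring-fusion CH S) | O=C1C=Cc2cc3c(c4ccc(O)c1c24)C1(Oc2cccc4cccc(c24)O1)[C@@H]1C(=O)C=C[C@]31O | target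

**Step count and risks**

Total steps: 11. Longest linear sequence: 11 steps (from 1; 7 and 16 enter as purchased fragments).

Steps most likely to fail:

Step 11 (Proposed new method). What may go wrong: migration of the wrong aryl group in the Criegee step, peroxide attack at the cyclopentenone or the enol silane, hydrolytic collapse of the orthoester to a lactone instead of C–C bond formation, and retro-aldol racemisation of the free β-hydroxy ketone if the work-up turns basic. Fallback, setting out from 21: a classical Baeyer–Villiger oxidation (mCPBA, CF3CO2H, CH2Cl2, then dilute acid) of the ring-opened diaryl ketone lets the 8-hydroxynaphthyl ester lactonise onto the tertiary alcohol with loss of naphthalene-1,8-diol, giving the spiro lactone F1. LiN(SiMe3)2 (THF, −78 °C) then moves the acyl group from oxygen to the α-carbon of the cyclopentenone (Dieckmann-type lactone-to-1,3-diketone rearrangement) to give the cis-fused hydroxy triketone F2. Acid-catalysed ketalisation of its aryl ketone with naphthalene-1,8-diol (TsOH, toluene, water removal) returns to the route at 26.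

Step 9. What may go wrong: slow addition or poor facial selectivity at the hindered β-aryl carbon, and dehydration or retro-aldol cleavage during the oxidation. Fallback, setting out from 15: Suzuki coupling with 5-methylfuran-2-boronic acid pinacol ester gives the aryl furan F3. Oxidative furan opening with dimethyldioxirane gives the Z-enedione F4. Base-mediated intramolecular aldol addition (aq. Na2CO3, THF) gives the racemic hydroxycyclopentenone F5, which PPTS closes to the racemic spiroketal F6. Preparative chromatography on a chiral stationary phase then returns to the route at 21.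

Step 5. What may go wrong: competing addition–elimination at the chlorine-bearing carbon, attack at the ring ketone, or poor solubility of the dianion. Fallback, setting out from 5: carbonylative Suzuki–Miyaura coupling with (8-methoxynaphthalen-1-yl)boronic acid (Pd(OAc)2, Xantphos, CO, K2CO3) gives the methoxy ketone F7. Peri-selective demethylation with BCl3 (CH2Cl2, −78 °C) gives 10, which is ketalised as in step 6 and returns to the route at 11.

**Further compounds**

F1 | step 11 | spiro lactone (phthalide-type lactone of the tertiary alcohol) | O=C1C=Cc2cc3c(c4ccc(O)c1c24)C(=O)O[C@@]35C=CC(=O)C5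
F2 | step 11 | cis-fused hydroxy triketone | O=C1C=Cc2cc3c(c4ccc(O)c1c24)C(=O)[C@@H]5C(=O)C=C[C@]35O
F3 | step 9 | 9-hydroxy-6-(2-methoxy-2H-naphtho[1,8-bc]furan-2-yl)-5-(5-methylfuran-2-yl)-1H-phenalen-1-one | O=C1C=Cc2cc(-c7ccc(C)o7)c(C4(OC)Oc5cccc6cccc4c56)c3ccc(O)c1c23
F4 | step 9 | Z-enedione (Z)-1-aryl-pent-2-ene-1,4-dione | O=C1C=Cc2cc(C(=O)/C=C\C(C)=O)c(C4(OC)Oc5cccc6cccc4c56)c3ccc(O)c1c23
F5 | step 9 | racemic 4-aryl-4-hydroxycyclopent-2-enone | O=C1C=Cc2cc(C7(O)C=CC(=O)C7)c(C4(OC)Oc5cccc6cccc4c56)c3ccc(O)c1c23
F6 | step 9 | racemic enone spiroketal | O=C1C=Cc2cc3c(c4ccc(O)c1c24)C5(Oc6cccc7cccc5c67)OC38C=CC(=O)C8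
F7 | step 5 | 2-chloro-6,7-dimethoxy-3-(8-methoxy-1-naphthoyl)-1H-phenalen-1-one | O=C1C(Cl)=C(C(=O)c4cccc5cccc(OC)c45)c2ccc(OC)c3c(OC)ccc1c23
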